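**Plan**

- Retrosynthesis: take off the hemisuccinate and the phenol protecting groups, then cut the lactone ring at C4–C3 and at C1–C8a (isochroman-1-one numbering). The ester unit C3–O2–C1(=O) stays whole as an O-alkyl N,N-diisopropylcarbamate.
- Enabling feature: in the lactone ring this ester unit is flanked by benzylic C4 and aryl C8a, which sit 1,3 on the hydroquinone ring. A carbamate on O2 makes C3 a configurationally stable carbanion and keeps C1 an acyl donor; a 2-bromobenzyl bromide is electrophilic at C4 and, after Br–Li exchange, nucleophilic at C8a.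
- Forward: the chain carbamate (4 steps from (R)-propylene oxide) and the arene dibromide (4 steps from bromohydroquinone) are joined in one flask by benzylation and O-to-C carbamoyl shift. Acid then closes the lactone ring, the only ring formed, and frees the side-chain hydroxyl; succinylation and hydrogenolysis finish.
- Stereochemistry: the side-chain carbinol (R) comes from (R)-propylene oxide; C3 (R) comes from (–)-sparteine-controlled α-lithiation and retentive benzylation.
- Helpers removed later: the aryl bromine (lost in the key step), the diisopropylamino group (lost on lactonisation), and the silyl and benzyl ethers.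

Key step: step 9

Remark: the structure is read as (3R) at the lactone carbon and (R) at the side-chain carbinol; benzylation of the non-stabilised α-lithio carbamate is taken to go with retention, as such carbanions generally do.

**Route**

Step 1
Reactants: 1 (R)-propylene oxide; 2 allylmagnesium bromide
Product: 3 (2R)-hex-5-en-2-ol
Conditions: CuI (10 mol%), THF, −30 to 0 °C; then H2O
Reagents that add atoms: none
Why: Copper-catalysed Grignard opening of a terminal epoxide should occur by SN2 at the unsubstituted carbon, so the C–O stereocenter of 1 is untouched and becomes the (R) side-chain carbinol.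

Step 2
Reactants: 3 (2R)-hex-5-en-2-ol
Product: 4 tert-butyl{[(2R)-hex-5-en-2-yl]oxy}dimethylsilane
Conditions: TBSCl, imidazole, DMF, 23 °C
Reagents that add atoms: tert-butyldimethylsilyl chloride, CC(C)(C)[Si](C)(C)Cl
Why: Imidazole-promoted silylation of a secondary alcohol should give an ether that tolerates the organolithium bases of step 9 and falls off under the acid of step 10.

Step 3
Reactants: 4 tert-butyl{[(2R)-hex-5-en-2-yl]oxy}dimethylsilane
Product: 6 (5R)-5-[(tert-butyldimethylsilyl)oxy]hexan-1-ol, via alkylborane 5 (not isolated)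
Conditions: 9-BBN, THF, 0 to 23 °C; then NaOH, H2O2, 0 to 23 °C
Reagents that add atoms: 9-borabicyclo[3.3.1]nonane, B1C2CCCC1CCC2 (its atoms stay in 5 only); hydrogen peroxide, OO
Why: Hydroboration–oxidation with a bulky borane should deliver only the anti-Markovnikov primary alcohol.

Step 4
Reactants: 6 (5R)-5-[(tert-butyldimethylsilyl)oxy]hexan-1-ol; 7 N,N-diisopropylcarbamoyl chloride
Product: 8 (5R)-5-[(tert-butyldimethylsilyl)oxy]hexyl N,N-diisopropylcarbamate
Conditions: Et3N, DMAP (cat.), CH2Cl2, reflux
Reagents that add atoms: none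
Why: O-Carbamoylation of a primary alcohol should give the hindered carbamate that directs α-lithiation and later supplies the lactone carbonyl carbon.

Step 5
Reactants: 9 2-bromobenzene-1,4-diol (bromohydroquinone)
Product: 10 1,4-bis(benzyloxy)-2-bromobenzene
Conditions: BnBr, K2CO3, DMF, 60 °C
Reagents that add atoms: benzyl bromide, BrCc1ccccc1
Why: Williamson ether synthesis on both phenols should give ethers that survive the lithium bases and the acid of the route and leave by hydrogenolysis at the end.

Step 6
Reactants: 10 1,4-bis(benzyloxy)-2-bromobenzene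
Product: 12 3,6-bis(benzyloxy)-2-bromobenzaldehyde, via aryllithium 11 (not isolated)
Conditions: LiN(i-Pr)2, THF, −78 °C; then DMF, −78 to 0 °C; then H2O
Reagents that add atoms: N,N-dimethylformamide, CN(C)C=O; lithium diisopropylamide, CC(C)N([Li])C(C)C (lithium stays in 11 only)
Why: Directed ortho-metalation by a lithium amide should remove the most acidic ring hydrogen, the one flanked by bromine and a benzyloxy group, and formylation with DMF at −78 °C should outrun loss of LiBr to the aryne.

Step 7
Reactants: 12 3,6-bis(benzyloxy)-2-bromobenzaldehyde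
Product: 13 [3,6-bis(benzyloxy)-2-bromophenyl]methanol
Conditions: NaBH4, MeOH/THF, 0 °C
Reagents that add atoms: none
Why: Borohydride reduction of an aromatic aldehyde should be clean and leave the aryl bromide and benzyl ethers alone.

Step 8
Reactants: 13 [3,6-bis(benzyloxy)-2-bromophenyl]methanol
Product: 14 1,4-bis(benzyloxy)-2-bromo-3-(bromomethyl)benzene
Conditions: CBr4, PPh3, CH2Cl2, 0 °C
Reagents that add atoms: carbon tetrabromide, BrC(Br)(Br)Br
Why: The Appel reaction should turn the benzylic alcohol into the bromide under neutral conditions that spare the benzyl ethers.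

Step 9
Reactants: 8 (5R)-5-[(tert-butyldimethylsilyl)oxy]hexyl N,N-diisopropylcarbamate; 14 1,4-bis(benzyloxy)-2-bromo-3-(bromomethyl)benzene
Product: 18 3,6-bis(benzyloxy)-2-[(2R,6R)-6-[(tert-butyldimethylsilyl)oxy]-2-hydroxyheptyl]-N,N-diisopropylbenzamide, via lithio carbamate 15 (not isolated), via bromoaryl carbamate 16 (not isolated), via aryllithium 17 (not isolated)
Conditions: s-BuLi, (–)-sparteine, Et2O, −78 °C; then 14 (limiting) in Et2O, −78 °C; then t-BuLi (2.1 equiv), −78 to 23 °C; then H2O
Reagents that add atoms: sec-butyllithium, CCC(C)[Li] (lithium stays in 15 only); tert-butyllithium, CC(C)(C)[Li] (lithium stays in 17 only)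
Why: Proposed new method: (–)-sparteine-complexed s-BuLi should remove the pro-S hydrogen on the carbamate-bearing carbon of 8 to give the chelated, configurationally stable (S)-α-lithio carbamate 15, which is benzylated by 14 with retention (SE2, front side) to forge C4–C3 in 16; t-BuLi then exchanges the aryl bromine for lithium, and aryllithium 17 adds to its own carbamate carbonyl and moves the carbamoyl group from O2 to C8a, forging C1–C8a. The closest known reaction types are the sparteine-mediated lithiation–substitution of O-alkyl carbamates and the anionic homo-Fries (Parham-type) O-to-C carbamoyl shift of ortho-lithiated benzyl and biaryl carbamates; their merger in one flask, with a single carbamate acting in turn as lithiation director, carrier of the C3 configuration and donor of the lactone carbonyl carbon, is what is new. The acyl shift passes through a six-membered cyclic tetrahedral intermediate formed by 6-exo-trig addition, which opens by loss of the secondary alkoxide, the better leaving group, so that 18 is isolated open-chain and the ring is closed for good in step 10. The one new stereocenter, C3, is set by the chiral diamine (reagent control), and the silyloxy-bearing center five bonds away should neither help nor hinder. The step needs SN2 attack at the benzylic bromide of 14 to outrun bromine–lithium exchange at its aryl bromide, which the much higher SN2 reactivity of a benzylic C–Br bond and the low exchange aptitude of the chelated α-oxy carbanion in Et2O at −78 °C should secure, and it needs 17 to attack the hindered carbamate and not the benzyl ethers, which the intramolecular six-membered geometry secures.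

Step 10
Reactants: 18 3,6-bis(benzyloxy)-2-[(2R,6R)-6-[(tert-butyldimethylsilyl)oxy]-2-hydroxyheptyl]-N,N-diisopropylbenzamide
Product: 19 (3R)-5,8-bis(benzyloxy)-3-[(4R)-4-hydroxypentyl]isochroman-1-one
Conditions: TsOH·H2O (3 equiv), toluene, 80 °C
Reagents that add atoms: none
Why: Acid-promoted intramolecular acyl transfer from the twisted tertiary benzamide to the neighbouring secondary hydroxyl (lactonisation, 6-exo-trig, diisopropylamine leaving as its ammonium salt) should close the lactone ring without breaking the C3–O bond, so C3 keeps its configuration, and the same acid with its water of hydration should cleave the silyl ether.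

Step 11
Reactants: 19 (3R)-5,8-bis(benzyloxy)-3-[(4R)-4-hydroxypentyl]isochroman-1-one; 20 succinic anhydride
Product: 21 4-{[(2R)-5-[(3R)-5,8-bis(benzyloxy)-1-oxoisochroman-3-yl]pentan-2-yl]oxy}-4-oxobutanoic acid
Conditions: DMAP, Et3N, CH2Cl2, 23 °C; then dilute HCl
Reagents that add atoms: none
Why: DMAP-catalysed ring opening of the cyclic anhydride by the only free hydroxyl should give the hemisuccinate, the phenols being masked as benzyl ethers.

Step 12
Reactants: 21 4-{[(2R)-5-[(3R)-5,8-bis(benzyloxy)-1-oxoisochroman-3-yl]pentan-2-yl]oxy}-4-oxobutanoic acid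
Product: 22 4-{[(2R)-5-[(3R)-5,8-dihydroxy-1-oxoisochroman-3-yl]pentan-2-yl]oxy}-4-oxobutanoic acid
Conditions: H2 (1 atm), Pd/C, EtOAc, 23 °C
Reagents that add atoms: none
Why: Hydrogenolysis of the two aryl benzyl ethers should free the hydroquinone under neutral conditions that leave the lactone, the succinate ester and both stereocenters (neither is benzylic) untouched.

**Compound list**

1 | (R)-propylene oxide, (2R)-2-methyloxirane | C[C@@H]1CO1 | starting material
2 | allylmagnesium bromide | C=CC[Mg]Br | starting material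
3 | (2R)-hex-5-en-2-ol | C[C@@H](O)CCC=C | intermediate
4 | tert-butyl{[(2R)-hex-5-en-2-yl]oxy}dimethylsilane | C[C@@H](O[Si](C)(C)C(C)(C)C)CCC=C | intermediate
5 | 9-{(5R)-5-[(tert-butyldimethylsilyl)oxy]hexyl}-9-borabicyclo[3.3.1]nonane | C[C@@H](O[Si](C)(C)C(C)(C)C)CCCCB1C2CCCC1CCC2 | intermediate
6 | (5R)-5-[(tert-butyldimethylsilyl)oxy]hexan-1-ol | C[C@@H](O[Si](C)(C)C(C)(C)C)CCCCO | intermediate
7 | N,N-diisopropylcarbamoyl chloride | CC(C)N(C(C)C)C(=O)Cl | starting material
8 | (5R)-5-[(tert-butyldimethylsilyl)oxy]hexyl N,N-diisopropylcarbamate | C[C@@H](O[Si](C)(C)C(C)(C)C)CCCCOC(=O)N(C(C)C)C(C)C | intermediate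
9 | 2-bromobenzene-1,4-diol (bromohydroquinone) | Oc1ccc(O)c(Br)c1 | starting material
10 | 1,4-bis(benzyloxy)-2-bromobenzene | Brc1cc(OCc2ccccc2)ccc1OCc1ccccc1 | intermediate
11 | [3,6-bis(benzyloxy)-2-bromophenyl]lithium | [Li]c1c(Br)c(OCc2ccccc2)ccc1OCc1ccccc1 | intermediate
12 | 3,6-bis(benzyloxy)-2-bromobenzaldehyde | O=Cc1c(Br)c(OCc2ccccc2)ccc1OCc1ccccc1 | intermediate
13 | [3,6-bis(benzyloxy)-2-bromophenyl]methanol | OCc1c(Br)c(OCc2ccccc2)ccc1OCc1ccccc1 | intermediate
14 | 1,4-bis(benzyloxy)-2-bromo-3-(bromomethyl)benzene | BrCc1c(Br)c(OCc2ccccc2)ccc1OCc1ccccc1 | intermediate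
15 | (1S,5R)-5-[(tert-butyldimethylsilyl)oxy]-1-lithiohexyl N,N-diisopropylcarbamate, as its (–)-sparteine complex | C[C@@H](O[Si](C)(C)C(C)(C)C)CCC[C@@H](OC(=O)N(C(C)C)C(C)C)[Li] | intermediate
16 | (2R,6R)-1-[3,6-bis(benzyloxy)-2-bromophenyl]-6-[(tert-butyldimethylsilyl)oxy]heptan-2-yl N,N-diisopropylcarbamate | C[C@@H](O[Si](C)(C)C(C)(C)C)CCC[C@@H](OC(=O)N(C(C)C)C(C)C)Cc1c(Br)c(OCc2ccccc2)ccc1OCc1ccccc1 | intermediate
17 | {3,6-bis(benzyloxy)-2-[(2R,6R)-6-[(tert-butyldimethylsilyl)oxy]-2-(diisopropylcarbamoyloxy)heptyl]phenyl}lithium | C[C@@H](O[Si](C)(C)C(C)(C)C)CCC[C@@H](OC(=O)N(C(C)C)C(C)C)Cc1c([Li])c(OCc2ccccc2)ccc1OCc1ccccc1 | intermediate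
18 | 3,6-bis(benzyloxy)-2-[(2R,6R)-6-[(tert-butyldimethylsilyl)oxy]-2-hydroxyheptyl]-N,N-diisopropylbenzamide | C[C@@H](O[Si](C)(C)C(C)(C)C)CCC[C@@H](O)Cc1c(C(=O)N(C(C)C)C(C)C)c(OCc2ccccc2)ccc1OCc1ccccc1 | intermediate
19 | (3R)-5,8-bis(benzyloxy)-3-[(4R)-4-hydroxypentyl]isochroman-1-one | C[C@@H](O)CCC[C@@H]1Cc2c(OCc3ccccc3)ccc(OCc3ccccc3)c2C(=O)O1 | intermediate
20 | succinic anhydride | O=C1CCC(=O)O1 | starting material
21 | 4-{[(2R)-5-[(3R)-5,8-bis(benzyloxy)-1-oxoisochroman-3-yl]pentan-2-yl]oxy}-4-oxobutanoic acid | C[C@H](CCC[C@@H]1Cc2c(OCc3ccccc3)ccc(OCc3ccccc3)c2C(=O)O1)OC(=O)CCC(=O)O | intermediate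
22 | 4-{[(2R)-5-[(3R)-5,8-dihydroxy-1-oxoisochroman-3-yl]pentan-2-yl]oxy}-4-oxobutanoic acid | C[C@H](CCC[C@@H]1Cc2c(O)ccc(O)c2C(=O)O1)OC(=O)CCC(=O)O | target

**Count and risks**

Total step count: 12. Longest linear sequence: 8 steps (steps 1–4 and 9–12; the arene branch, steps 5–8 and 9–12, is equally long).

Steps most likely to fail:

1. Step 9 (Proposed new method). Electron transfer or bromine–lithium exchange between the lithio carbamate and the dibromide could compete with SN2 benzylation, which would lower conversion and erode the configuration at C3; the carbamoyl shift onto the hindered carbamate could also stall. The fallback uses known chemistry, sets out from 8 and 14 and returns at 19. Dibromide 14 is borylated at the benzylic position (B2pin2, CuI, PPh3, LiOt-Bu, DMF) to give 2-[3,6-bis(benzyloxy)-2-bromobenzyl]-4,4,5,5-tetramethyl-1,3,2-dioxaborolane F1. Lithio carbamate 15, made from 8 as in step 9, is trapped by F1 to give the lithium boronate complex F2. Warming with MgBr2·OEt2 should trigger 1,2-migration of the benzyl group with loss of the carbamate (Matteson-type homologation, inversion at carbon) to give the secondary boronic ester F3. Oxidation with NaOH/H2O2 (retention) should give the (2R,6R) bromo alcohol F4. Carbonylative lactonisation (Pd(OAc)2, Xantphos, CO 1 atm, Et3N, toluene, 100 °C) should give the silyl-protected lactone F5, and TsOH·H2O in MeOH should remove the silyl group to return 19.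

2. Step 10. Acyl transfer from the doubly ortho-substituted diisopropylamide may be slow, and forcing acid may cause loss or migration of the benzyl ethers. The fallback sets out from 18 and returns at 19. HF·pyridine in THF should remove the silyl group to give the diol amide F6. Cp2Zr(H)Cl in THF should reduce the tertiary amide to the aldehyde, which is trapped by the neighbouring hydroxyl as the lactol F7. MnO2 in CH2Cl2 should oxidise the benzylic lactol, and not the unactivated secondary alcohol, to lactone 19.

3. Step 6. The aryllithium may lose LiBr to an aryne before it is formylated, or metalation may occur at other sites. The fallback sets out from 10 and returns at 12, with the order of bromine and formyl introduction reversed. Bromine–lithium exchange on 10 (n-BuLi, THF, −78 °C) and DMF should give 2,5-bis(benzyloxy)benzaldehyde F8. Lithium N,N,N′-trimethylethylenediamide adds to the formyl group to give the lithium α-amino alkoxide F9. This group should direct n-BuLi to the ring position between the masked formyl group and the neighbouring benzyloxy group, giving the aryllithium F10. 1,2-Dibromotetrachloroethane then installs bromine, and aqueous work-up frees the aldehyde to return 12.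

**Further compounds**

F1 | step 9 | 2-[3,6-bis(benzyloxy)-2-bromobenzyl]-4,4,5,5-tetramethyl-1,3,2-dioxaborolane | CC1(C)OB(Cc2c(Br)c(OCc3ccccc3)ccc2OCc2ccccc2)OC1(C)C
F2 | step 9 | lithium [3,6-bis(benzyloxy)-2-bromobenzyl]{(1S,5R)-5-[(tert-butyldimethylsilyl)oxy]-1-(diisopropylcarbamoyloxy)hexyl}(pinacolato)borate | [Li+].C[C@@H](O[Si](C)(C)C(C)(C)C)CCC[C@@H](OC(=O)N(C(C)C)C(C)C)[B-]1(Cc2c(Br)c(OCc3ccccc3)ccc2OCc2ccccc2)OC(C)(C)C(C)(C)O1
F3 | step 9 | tert-butyl{[(2R,6R)-7-[3,6-bis(benzyloxy)-2-bromophenyl]-6-(4,4,5,5-tetramethyl-1,3,2-dioxaborolan-2-yl)heptan-2-yl]oxy}dimethylsilane | C[C@@H](O[Si](C)(C)C(C)(C)C)CCC[C@@H](B1OC(C)(C)C(C)(C)O1)Cc1c(Br)c(OCc2ccccc2)ccc1OCc1ccccc1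
F4 | step 9 | (2R,6R)-1-[3,6-bis(benzyloxy)-2-bromophenyl]-6-[(tert-butyldimethylsilyl)oxy]heptan-2-ol | C[C@@H](O[Si](C)(C)C(C)(C)C)CCC[C@@H](O)Cc1c(Br)c(OCc2ccccc2)ccc1OCc1ccccc1
F5 | step 9 | (3R)-5,8-bis(benzyloxy)-3-{(4R)-4-[(tert-butyldimethylsilyl)oxy]pentyl}isochroman-1-one | C[C@@H](O[Si](C)(C)C(C)(C)C)CCC[C@@H]1Cc2c(OCc3ccccc3)ccc(OCc3ccccc3)c2C(=O)O1
F6 | step 10 | 3,6-bis(benzyloxy)-2-[(2R,6R)-2,6-dihydroxyheptyl]-N,N-diisopropylbenzamide | C[C@@H](O)CCC[C@@H](O)Cc1c(C(=O)N(C(C)C)C(C)C)c(OCc2ccccc2)ccc1OCc1ccccc1
F7 | step 10 | (3R)-5,8-bis(benzyloxy)-3-[(4R)-4-hydroxypentyl]isochroman-1-ol (both configurations at C1) | C[C@@H](O)CCC[C@@H]1Cc2c(OCc3ccccc3)ccc(OCc3ccccc3)c2C(O)O1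
F8 | step 6 | 2,5-bis(benzyloxy)benzaldehyde | O=Cc1cc(OCc2ccccc2)ccc1OCc1ccccc1
F9 | step 6 | lithium [2,5-bis(benzyloxy)phenyl]{[2-(dimethylamino)ethyl](methyl)amino}methanolate | [Li]OC(N(C)CCN(C)C)c1cc(OCc2ccccc2)ccc1OCc1ccccc1
F10 | step 6 | lithium [3,6-bis(benzyloxy)-2-lithiophenyl]{[2-(dimethylamino)ethyl](methyl)amino}methanolate | [Li]OC(N(C)CCN(C)C)c1c([Li])c(OCc2ccccc2)ccc1OCc1ccccc1
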